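**Plan**

- Retrosynthetic cuts, in order: the C7/C14 oxirane (from a C7=C14 enone); C7–C8 and C8–C9 together (C7 enol triflate + CO + C9–C11 vinylstannane); the C3–O–C4 oxirane (C3–OH onto a C4 sulfonate); C2–O and C3–O (dihydroxylation of C2=C3); C1–O and C4–O together (O2 across a ring diene); the diene from (R)-carvone.
- Enabling feature: the carbocycle carries oxygen on the four contiguous atoms C1–C4, with C1–O trans to the C6 branch. This is the imprint of 1,4-addition of O2 to a C1=C2–C3=C4 ring diene followed by oxidation of the shifted C2=C3 alkene.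
- Forward ring order: carbocycle from carvone; peroxide bridge (1,2-dioxene) closed at step 5 and reduced open at step 6; ring oxirane closed at step 14; chain joined at step 16; chain oxirane closed at step 17.
- Stereochemistry: C6 from (R)-carvone; C1 and C4 from O2 adding anti to the C6 group; C3 from OsO4 anti to both allylic oxygens; C4 inverted on oxirane closure; C7 from A(1,3)-controlled closure of a peroxy enolate; C9=C10 (E) from syn hydrostannylation.

Key step: step 5

Remark: atom numbers are those of the target (ring: C1 acyloxy CH, C2 ketone, C3 methyl-bearing oxirane carbon, C4 oxirane CH, C5 CH2, C6 branch CH; chain: C7 oxirane carbon, C14 its CH2, C8 ketone, C9=C10, C11 carbinol). The target SMILES is read as (1S,3S,4S,6R,7R) in this numbering.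

**Route**

Step 1
Reactants: 1 (R)-carvone
Product: 3 (5R)-5-acetyl-2-methylcyclohex-2-en-1-one, via ozonide 2 (not isolated)
Conditions: O3, CH2Cl2, −78 °C (Sudan red end point); then PPh3, −78 °C → rt
Reagents that add atoms: ozone, [O-][O+]=O
Why: Chemoselective ozonolysis (1,3-dipolar cycloaddition, Criegee rearrangement to the 1,2,4-trioxolane, phosphine reduction): electrophilic ozone takes the electron-rich 1,1-disubstituted isopropenyl alkene well before the electron-poor enone, and C6 is not touched.

Step 2
Reactants: 3 (5R)-5-acetyl-2-methylcyclohex-2-en-1-one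
Product: 4 (5R)-2-methyl-5-(2-methyl-1,3-dioxolan-2-yl)cyclohex-2-en-1-one
Conditions: Me3SiOCH2CH2OSiMe3, Me3SiOTf (cat.), CH2Cl2, −78 → −20 °C; pyridine quench
Reagents that add atoms: 1,2-bis(trimethylsilyloxy)ethane, C[Si](C)(C)OCCO[Si](C)(C)C
Why: Noyori ketalisation: the saturated methyl ketone is ketalised while the less electrophilic conjugated ring ketone is left alone, and the cold non-enolising medium protects the C6 stereocentre alpha to the acetyl group.

Step 3
Reactants: 4 (5R)-2-methyl-5-(2-methyl-1,3-dioxolan-2-yl)cyclohex-2-en-1-one; 5 p-toluenesulfonyl hydrazide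
Product: 6 (E)-tosylhydrazone of 4
Conditions: MeOH, rt → 40 °C
Reagents that add atoms: none
Why: Hydrazone condensation at the only free carbonyl group without added acid, so the dioxolane survives; the sulfonamide nitrogen settles syn to the C1 methylene, away from the methyl-bearing alkene carbon.

Step 4
Reactants: 6 (E)-tosylhydrazone of 4
Product: 8 2-methyl-2-[(1R)-4-methylcyclohexa-2,4-dien-1-yl]-1,3-dioxolane, via vinyllithium 7 (not isolated)
Conditions: MeLi (3 equiv), Et2O, 0 °C → rt; then H2O
Reagents that add atoms: none
Why: Shapiro reaction of an α,β-unsaturated tosylhydrazone: the dianion forms by deprotonation at the α′ methylene C1, loss of sulfinate and N2 leaves the C2 vinyllithium with the new C1=C2 bond conjugated to C3=C4, and water protonates C2; the dioxolane and C6 are inert to MeLi.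

Step 5
Reactants: 8 2-methyl-2-[(1R)-4-methylcyclohexa-2,4-dien-1-yl]-1,3-dioxolane; 9 dioxygen
Product: 10 endoperoxide 2-methyl-2-(5-methyl-2,3-dioxabicyclo[2.2.2]oct-5-en-7-yl)-1,3-dioxolane with the O–O bridge on the face opposite the dioxolanyl group
Conditions: O2, tetraphenylporphyrin (cat.), CH2Cl2, white LED, −78 °C
Reagents that add atoms: none
Why: Sensitised singlet oxygen adds to the ring-locked s-cis diene in a concerted suprafacial [4+2] cycloaddition that forms C1–O and C4–O together; the closest known reaction type is the dye-sensitised photooxygenation of α-terpinene and α-phellandrene to ascaridole-type endoperoxides. The new six-membered 1,2-dioxene ring (the peroxide bridge of the bicyclo[2.2.2]octene) is closed by the cycloaddition itself, both ends at once. C1 and C4 are both controlled by the C6 stereocentre: the fully substituted dioxolanyl carbon lies over one diene face when pseudoaxial and still hinders the developing bridge on that side when pseudoequatorial, so oxygen should bind on the other face and both C–O bonds come out trans to the C6 branch. The step needs facial selectivity and cycloaddition over the ene path; the first rests on the bulk of the quaternary ketal carbon, which is larger than the isopropyl group of α-phellandrene, the second on the cisoid cyclic diene, which cycloadds faster than its C3=C4 alkene reacts by the ene path, helped by the low temperature. The ketal is inert to singlet oxygen, and the peroxide is kept cold and reduced at once.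

Step 6
Reactants: 10 endoperoxide
Product: 11 3-methyl-6-(2-methyl-1,3-dioxolan-2-yl)cyclohex-2-ene-1,4-diol with both hydroxyls trans to the C6 group
Conditions: thiourea, MeOH, rt
Reagents that add atoms: none
Why: Thiourea reduction of a bicyclic endoperoxide: sulfur attacks only the O–O bond, so both C–O bonds and the configurations at C1 and C4 are kept and the cis-2-ene-1,4-diol results with alkene and ketal intact.

Step 7
Reactants: 11 cis-ene-diol
Product: 12 C4 tert-butyldimethylsilyl ether of 11
Conditions: t-BuMe2SiCl (1.05 equiv), imidazole, CH2Cl2, −20 → 0 °C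
Reagents that add atoms: tert-butyldimethylsilyl chloride, CC(C)(C)[Si](C)(C)Cl
Why: Regioselective silyl ether formation: the C1 hydroxyl is flanked by C6 with its quaternary dioxolanyl carbon, so one equivalent of the bulky silyl chloride should take the C4 hydroxyl, whose neighbours are only a CH2 and the planar C3.

Step 8
Reactants: 12 C4 silyl ether; 13 3-methylbutanoyl chloride
Product: 14 C1 3-methylbutanoate of 12
Conditions: pyridine, DMAP (cat.), CH2Cl2, 0 °C → rt
Reagents that add atoms: none
Why: DMAP-catalysed acyl transfer to the remaining hindered secondary allylic hydroxyl; no bond to C1 is broken, so its configuration is retained.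

Step 9
Reactants: 14 ester with dioxolane
Product: 15 methyl ketone (C6 acetyl in place of the dioxolane)
Conditions: PPTS, acetone/H2O (9:1), 50 °C
Reagents that add atoms: water, O
Why: Acid-catalysed ketal hydrolysis through the oxocarbenium ion with a weak pyridinium acid that is too mild to ionise the allylic ester or remove the secondary silyl ether; the acetyl group trans to C1–O is the more stable arrangement should C6 enolise.

Step 10
Reactants: 15 methyl ketone
Product: 17 enol triflate with C6–C(OTf)=CH2, via potassium enolate 16 (not isolated)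
Conditions: KN(SiMe3)2, THF, −78 °C; then N-(5-chloropyridin-2-yl)bis(trifluoromethanesulfonimide), −78 °C
Reagents that add atoms: N-(5-chloropyridin-2-yl)bis(trifluoromethanesulfonimide) (Comins' reagent), O=S(=O)(N(c1ccc(Cl)cn1)S(=O)(=O)C(F)(F)F)C(F)(F)F
Why: Kinetic enolate formation and O-sulfonylation: the bulky amide removes a methyl proton at −78 °C much faster than the hindered C6 methine or the ester α-protons, and trapping at the same temperature gives the 1,1-disubstituted enol triflate before the enolate can move to the C6 side and expel the C1 acyloxy group.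

Step 11
Reactants: 17 enol triflate
Product: 18 C2,C3-diol with both new hydroxyls cis to the C6 branch
Conditions: OsO4 (5 mol %), NMO, citric acid, t-BuOH/H2O, rt
Reagents that add atoms: osmium tetroxide, O=[Os](=O)(=O)=O; N-methylmorpholine N-oxide, C[N+]1([O-])CCOCC1; water, O
Why: Upjohn dihydroxylation: OsO4 adds syn to the trisubstituted C2=C3 alkene rather than to the triflate-deactivated C7=C14 alkene and anti to both allylic oxygens at C1 and C4 (Kishi's rule), which sets C3 with its hydroxyl cis to the C6 branch; the acidic medium holds back acyl migration from C1 to C2.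

Step 12
Reactants: 18 C2,C3-diol
Product: 19 C2 ketone with tertiary C3 hydroxyl
Conditions: Dess–Martin periodinane, CH2Cl2, rt
Reagents that add atoms: none
Why: Dess–Martin oxidation: only the secondary C2 hydroxyl can be oxidised, and the non-basic medium leaves the silyl ether, ester and enol triflate alone and does not epimerise C1.

Step 13
Reactants: 19 α-ketol silyl ether
Product: 20 C4 alcohol (C3,C4-trans-diol)
Conditions: HF·pyridine, THF/pyridine, 0 °C → rt
Reagents that add atoms: none
Why: Fluoride-mediated desilylation driven by the Si–F bond; buffered HF·pyridine is not basic, so the α-acyloxy ketone, the tertiary α-ketol and the enol triflate are not disturbed.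

Step 14
Reactants: 20 C3,C4-diol
Product: 22 ring-complete enol triflate with the C3–O–C4 oxirane cis to the C6 branch, via mesylate 21 (not isolated)
Conditions: MsCl, Et3N, CH2Cl2, −10 °C; then DBU, rt
Reagents that add atoms: none
Why: Mesylation of the only secondary hydroxyl, then intramolecular Williamson etherification (3-exo-tet): the C3 alkoxide, trans-diaxial to the C4 mesylate, displaces it with inversion at C4, and C3 carries no hydrogen, which rules out E1cB loss of the mesylate.

Step 15
Reactants: 23 2-methylbut-3-yn-2-ol
Product: 24 (E)-2-methyl-4-(tributylstannyl)but-3-en-2-ol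
Conditions: Bu3SnH, PdCl2(PPh3)2 (2 mol %), THF, rt
Reagents that add atoms: tributyltin hydride, CCCC[SnH](CCCC)CCCC
Why: Palladium-catalysed hydrostannylation: syn addition of Sn–H across the terminal alkyne, with tin steered to the terminal carbon by the bulky tertiary carbinol, gives the (E)-vinylstannane.

Step 16
Reactants: 22 ring-complete enol triflate; 24 (E)-vinylstannane
Product: 25 cross-conjugated dienone with C6–C(=CH2)–C(=O)–CH=CH–C(CH3)2OH
Conditions: CO (3 atm), Pd(PPh3)4 (5 mol %), LiCl, THF, 55 °C
Reagents that add atoms: carbon monoxide, [C-]#[O+]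
Why: Carbonylative Stille coupling: oxidative addition of zerovalent palladium into the enol triflate, CO insertion, transmetalation of the vinylstannane with retention of E geometry and reductive elimination form C7–C8 and C8–C9 in one step, with CO pressure suppressing direct coupling and the free tertiary alcohol, ester and epoxy ketone tolerated.

Step 17
Reactants: 25 dienone
Product: 26 target, (1S,3S,4R,6S)-4-[(2R)-2-[(2E)-4-hydroxy-4-methylpent-2-enoyl]oxiran-2-yl]-1-methyl-2-oxo-7-oxabicyclo[4.1.0]heptan-3-yl 3-methylbutanoate
Conditions: t-BuOOH (in decane), DBU, CH2Cl2, 0 °C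
Reagents that add atoms: tert-butyl hydroperoxide, CC(C)(C)OO
Why: Weitz–Scheffer nucleophilic epoxidation: the peroxide anion adds to the unsubstituted C14 terminus rather than to C10, which is shielded by the quaternary carbinol, and the C7 enolate should close onto oxygen from the face flanked by C5H2 rather than by the C1 acyloxy methine while C6–H eclipses the enolate double bond (A(1,3) strain), giving the (7R) oxirane; DBU is non-nucleophilic and spares the ester.

**Compound list**

1 | (R)-carvone, (5R)-2-methyl-5-(prop-1-en-2-yl)cyclohex-2-en-1-one | CC1=CC[C@H](CC1=O)C(C)=C | starting material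
2 | ozonide of 1, (5R)-2-methyl-5-(3-methyl-1,2,4-trioxolan-3-yl)cyclohex-2-en-1-one, both epimers at the trioxolane carbon, not isolated | CC1=CC[C@H](CC1=O)C1(C)OCOO1 | intermediate
3 | (5R)-5-acetyl-2-methylcyclohex-2-en-1-one | CC1=CC[C@H](CC1=O)C(C)=O | intermediate
4 | (5R)-2-methyl-5-(2-methyl-1,3-dioxolan-2-yl)cyclohex-2-en-1-one | CC1=CC[C@H](CC1=O)C1(C)OCCO1 | intermediate
5 | p-toluenesulfonyl hydrazide | Cc1ccc(cc1)S(=O)(=O)NN | starting material
6 | (E)-tosylhydrazone of 4, sulfonamide nitrogen syn to the ring CH2 that becomes C1 | CC1=CC[C@H](C/C1=N\NS(=O)(=O)c1ccc(C)cc1)C1(C)OCCO1 | intermediate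
7 | vinyllithium, diene 8 lithiated at C2, not isolated | C1=C([Li])C(C)=CC[C@H]1C1(C)OCCO1 | intermediate
8 | 2-methyl-2-[(1R)-4-methylcyclohexa-2,4-dien-1-yl]-1,3-dioxolane (diene C1=C2–C3(CH3)=C4) | C1=CC(C)=CC[C@H]1C1(C)OCCO1 | intermediate
9 | dioxygen | O=O | starting material
10 | endoperoxide, 2-methyl-2-(5-methyl-2,3-dioxabicyclo[2.2.2]oct-5-en-7-yl)-1,3-dioxolane, C1–O and C4–O both trans to the C6 dioxolanyl group | O1O[C@@H]2C=C(C)[C@H]1C[C@H]2C3(C)OCCO3 | intermediate
11 | 3-methyl-6-(2-methyl-1,3-dioxolan-2-yl)cyclohex-2-ene-1,4-diol, hydroxyls cis to each other and trans to the C6 group | O[C@@H]1C=C(C)[C@H](O)C[C@H]1C1(C)OCCO1 | intermediate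
12 | C4 tert-butyldimethylsilyl ether of 11, C1 hydroxyl free | O[C@@H]1C=C(C)[C@H](O[Si](C)(C)C(C)(C)C)C[C@H]1C1(C)OCCO1 | intermediate
13 | 3-methylbutanoyl chloride (isovaleryl chloride) | CC(C)CC(Cl)=O | starting material
14 | C1 3-methylbutanoate of 12 | CC(C)CC(=O)O[C@@H]1C=C(C)[C@H](O[Si](C)(C)C(C)(C)C)C[C@H]1C1(C)OCCO1 | intermediate
15 | methyl ketone, as 14 with C6 acetyl in place of the dioxolane | CC(C)CC(=O)O[C@@H]1C=C(C)[C@H](O[Si](C)(C)C(C)(C)C)C[C@H]1C(C)=O | intermediate
16 | potassium enolate of 15 on the methyl side (C7=C14), not isolated | CC(C)CC(=O)O[C@@H]1C=C(C)[C@H](O[Si](C)(C)C(C)(C)C)C[C@H]1C(=C)[O-].[K+] | intermediate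
17 | enol triflate, C6–C(OSO2CF3)=CH2, ring as in 15 | CC(C)CC(=O)O[C@@H]1C=C(C)[C@H](O[Si](C)(C)C(C)(C)C)C[C@H]1C(=C)OS(=O)(=O)C(F)(F)F | intermediate
18 | C2,C3-diol of 17, both new hydroxyls cis to the C6 branch, C3 methyl trans to it | CC(C)CC(=O)O[C@@H]1[C@@H](O)[C@@](C)(O)[C@H](O[Si](C)(C)C(C)(C)C)C[C@H]1C(=C)OS(=O)(=O)C(F)(F)F | intermediate
19 | C2 ketone of 18, tertiary C3 hydroxyl kept | CC(C)CC(=O)O[C@@H]1C(=O)[C@@](C)(O)[C@H](O[Si](C)(C)C(C)(C)C)C[C@H]1C(=C)OS(=O)(=O)C(F)(F)F | intermediate
20 | C4 alcohol from 19, C3–OH and C4–OH trans | CC(C)CC(=O)O[C@@H]1C(=O)[C@@](C)(O)[C@H](O)C[C@H]1C(=C)OS(=O)(=O)C(F)(F)F | intermediate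
21 | C4 methanesulfonate of 20, not isolated | CC(C)CC(=O)O[C@@H]1C(=O)[C@@](C)(O)[C@H](OS(C)(=O)=O)C[C@H]1C(=C)OS(=O)(=O)C(F)(F)F | intermediate
22 | ring-complete enol triflate: C1 isovalerate trans to the C6 branch, C2 ketone, C3–O–C4 oxirane cis to the C6 branch, C6–C(OSO2CF3)=CH2 | CC(C)CC(=O)O[C@@H]1C(=O)[C@@]2(C)O[C@H]2C[C@H]1C(=C)OS(=O)(=O)C(F)(F)F | intermediate
23 | 2-methylbut-3-yn-2-ol | CC(C)(O)C#C | starting material
24 | (E)-2-methyl-4-(tributylstannyl)but-3-en-2-ol | CCCC[Sn](CCCC)(CCCC)/C=C/C(C)(C)O | intermediate
25 | dienone, ring as in 22 with C6–C(=CH2)–C(=O)–(E)-CH=CH–C(CH3)2OH | CC(C)CC(=O)O[C@@H]1C(=O)[C@@]2(C)O[C@H]2C[C@H]1C(=C)C(=O)/C=C/C(C)(C)O | intermediate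
26 | CNP0292003.1, (1S,3S,4R,6S)-4-[(2R)-2-[(2E)-4-hydroxy-4-methylpent-2-enoyl]oxiran-2-yl]-1-methyl-2-oxo-7-oxabicyclo[4.1.0]heptan-3-yl 3-methylbutanoate | CC(C)CC(=O)O[C@@H]1C(=O)[C@@]2(C)O[C@H]2C[C@H]1[C@]1(C(=O)/C=C/C(C)(C)O)CO1 | target

**Step count and risks**

Total: 17 steps. Longest linear sequence: 16 steps (steps 1–14, 16 and 17); step 15 is the one-step branch to stannane 24.

Step 5. Singlet oxygen may add in part to the diene face syn to the C6 group, and ene-type hydroperoxidation at C3=C4 or oxidative aromatisation of the diene may compete, so the yield of 10 would fall. The fallback builds the same diol by polar chemistry and sets out from enone 4. Weitz–Scheffer epoxidation (H2O2, NaOH, MeOH, 0 °C) should give the oxirane trans to the C6 group, the face alkaline peroxide prefers in carvone-type enones and the one C4–O needs at this stage: trans-epoxy ketone F1. Enolisation toward C1 (LiN(SiMe3)2, THF, −78 °C) and oxidation with 2-(phenylsulfonyl)-3-phenyloxaziridine anti to the neighbouring C6 group should give α′-hydroxy epoxy ketone F2. Wharton transposition (N2H4·H2O, AcOH cat., MeOH, 0 °C → rt) then shifts the functionality to C2=C3 and C4–OH with retention at C4, and the route is rejoined at diol 11.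

Step 17. Closure of the peroxy enolate at C7 may show poor facial selectivity and give both C7 epimers, and the basic medium may epimerise C1 or attack the ester. The fallback sets C7 under reagent control and sets out from enol triflate 22. Stille coupling with (tributylstannyl)methanol (Pd(PPh3)4, LiCl, dioxane, 90 °C) gives 2-substituted allylic alcohol F3. Sharpless asymmetric epoxidation (Ti(OiPr)4, L-(+)-diethyl tartrate, t-BuOOH, 4 Å sieves, CH2Cl2, −20 °C) should give epoxy alcohol F4 with the C7 arrangement of the target. Dess–Martin oxidation gives epoxy aldehyde F5. Stannane 24 and I2 (CH2Cl2, 0 °C) give (E)-vinyl iodide F6, which is added to F5 under Nozaki–Hiyama–Kishi conditions (CrCl2, NiCl2 cat., DMSO, rt) to give C8 carbinol F7 as both C8 epimers. Dess–Martin oxidation of F7 comes back to the route at target 26.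

Step 16. CO insertion at the α-branched vinylpalladium species may be slow, so direct coupling without CO would compete, and zerovalent palladium may isomerise the epoxy ketone on heating. The fallback forms C7–C8 by carbonyl addition and sets out from enol triflate 22. Cross-metathesis of 2-methylbut-3-en-2-ol with crotonaldehyde (second-generation Grubbs catalyst, CH2Cl2, 40 °C) gives (E)-4-hydroxy-4-methylpent-2-enal F8. Nozaki–Hiyama–Kishi coupling of 22 with F8 (CrCl2, NiCl2 cat., DMF, rt), which spares the ring ketone and the ester, gives bis-allylic carbinol F9 as both C8 epimers. Dess–Martin oxidation of F9 comes back to the route at dienone 25.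

**Further compounds**

F1 | step 5 | trans-epoxy ketone, 1-methyl-4-(2-methyl-1,3-dioxolan-2-yl)-7-oxabicyclo[4.1.0]heptan-2-one with the oxirane trans to the dioxolanyl group | C1C(=O)[C@]2(C)O[C@@H]2C[C@H]1C1(C)OCCO1
F2 | step 5 | α′-hydroxy epoxy ketone, F1 with a C1 hydroxyl trans to the dioxolanyl group | O[C@@H]1C(=O)[C@]2(C)O[C@@H]2C[C@H]1C1(C)OCCO1
F3 | step 17 | allylic alcohol, ring as in 22 with C6–C(=CH2)–CH2OH | CC(C)CC(=O)O[C@@H]1C(=O)[C@@]2(C)O[C@H]2C[C@H]1C(=C)CO
F4 | step 17 | epoxy alcohol, ring as in 22 with C6 bearing a 2-(hydroxymethyl)oxiran-2-yl group, C7 arranged as in the target | CC(C)CC(=O)O[C@@H]1C(=O)[C@@]2(C)O[C@H]2C[C@H]1[C@]1(CO)CO1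
F5 | step 17 | epoxy aldehyde, F4 with C8 as CHO | CC(C)CC(=O)O[C@@H]1C(=O)[C@@]2(C)O[C@H]2C[C@H]1[C@]1(C=O)CO1
F6 | step 17 | (E)-4-iodo-2-methylbut-3-en-2-ol | CC(C)(O)/C=C/I
F7 | step 17 | C8 carbinol of the target, both C8 epimers | CC(C)CC(=O)O[C@@H]1C(=O)[C@@]2(C)O[C@H]2C[C@H]1[C@]1(C(O)/C=C/C(C)(C)O)CO1
F8 | step 16 | (E)-4-hydroxy-4-methylpent-2-enal | CC(C)(O)/C=C/C=O
F9 | step 16 | C8 carbinol of dienone 25, both C8 epimers | CC(C)CC(=O)O[C@@H]1C(=O)[C@@]2(C)O[C@H]2C[C@H]1C(=C)C(O)/C=C/C(C)(C)O
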